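**Assumption:** the target SMILES has no stereocentre and no stereogenic double bond, so the compound is achiral and no enantiocontrol is needed. Methyl 3-hydroxy-5-methylbenzoate is taken as a catalogue compound.

**Retrosynthetic overview**
1. The target ketone is an isomer of a 1,3-bis(aryloxy)acetone. Both aryl–CH2 bonds are traced back to aryl–O–CH2 ether bonds, which two [3,3] shifts through the silyl enol ether relay from O to the ortho carbons while the ketone oxygen stays in place.
2. The 1,3-bis(aryloxy)acetone is cut at its two C–O ether bonds into the ring A phenol, the ring B phenol and 1,3-dichloroacetone.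
3. The ring B phenol comes from 2-chloro-1,3-dimethoxybenzene by C–H borylation/oxidation, which places the C–O bond at the only unhindered position.
4. No ring is built. Both benzene rings are bought; ring B is oxygenated first, then ring A and ring B are joined to the three-carbon unit.

**Route**

Step 1
Reactants: 1 2-chloro-1,3-dimethoxybenzene
Product: 3 4-chloro-3,5-dimethoxyphenol, via aryl pinacol boronate 2 (not isolated)
Conditions: [Ir(OMe)(cod)]2 (1.5 mol %), 4,4'-di-tert-butyl-2,2'-bipyridine (3 mol %), B2pin2 (0.6 equiv), THF, 80 °C; then acetone/H2O, Oxone (2KHSO5·KHSO4·K2SO4), rt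
Reagents that add atoms: potassium peroxymonosulfate KHSO5 (active salt of Oxone), [K+].[O-]S(=O)(=O)OO
Why: Sterically controlled iridium-catalysed aromatic C–H borylation reaches only C5 of 1, the one C–H bond without an ortho substituent, and one-pot oxidation of the C–B bond gives the symmetrical phenol.

Step 2
Reactants: 4 methyl 3-hydroxy-5-methylbenzoate; 5 1,3-dichloropropan-2-one (1,3-dichloroacetone)
Product: 6 methyl 3-(3-chloro-2-oxopropoxy)-5-methylbenzoate
Conditions: 5 (3 equiv), K2CO3, KI (10 mol %), acetone, 0 °C → rt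
Reagents that add atoms: none
Why: Williamson ether synthesis in which the phenoxide of 4 displaces one chloride of the α,α'-dichloro ketone by SN2, the threefold excess of 5 keeping the second chloride in place.

Step 3
Reactants: 6 methyl 3-(3-chloro-2-oxopropoxy)-5-methylbenzoate; 3 4-chloro-3,5-dimethoxyphenol
Product: 7 methyl 3-[3-(4-chloro-3,5-dimethoxyphenoxy)-2-oxopropoxy]-5-methylbenzoate
Conditions: K2CO3, KI (10 mol %), acetone, 40 °C
Reagents that add atoms: none
Why: Second Williamson etherification in which the unhindered phenoxide of 3 displaces the remaining α-keto chloride, joining both aromatic rings to the three-carbon ketone through two C–O bonds.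

Step 4
Reactants: 7 methyl 3-[3-(4-chloro-3,5-dimethoxyphenoxy)-2-oxopropoxy]-5-methylbenzoate
Product: 14 methyl 2-[3-(3-chloro-6-hydroxy-2,4-dimethoxyphenyl)-2-oxopropyl]-3-hydroxy-5-methylbenzoate, via ring A side enol silane 8 (not isolated), via ring B side enol silane 9 (not isolated), via ring B rearranged ether 10 (not isolated), via ring A rearranged ether 11 (not isolated), via tris-silyl enol ether 12 (not isolated), via isomeric tris-silyl enol ether 13 (not isolated)
Conditions: TMSOTf (1.3 equiv), Et3N (2 equiv), PhMe, 0 °C → rt, Et3NH·OTf layer removed; BSA (6 equiv), 1,2-Cl2C6H4, 180 °C, sealed; then aq. citric acid, THF, 0 °C → rt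
Reagents that add atoms: none
Why: Proposed new method: a relay double aromatic Claisen rearrangement in which the ketone oxygen, held as a silyl enol ether, supplies the C=C bond twice: in 8 only the ring B ether is allylic, so a first [3,3] shift joins a ring B ortho carbon (both are equivalent) to the enol carbon that carries the ring A aryloxy group, giving 10 after BSA caps the new phenol (which stops protodesilylation of the enol ether and ortho-quinone methide loss of aryloxide); the ring A ether is now allylic and benzylic, so a second [3,3] shift joins ring A C2 (next to the ester and para to methyl, the site that a meta acceptor and a para alkyl group both favour, though not exclusively) to the terminal CH2 and regenerates a silyl enol ether at the same carbon (12); regioisomer 9 runs the mirror sequence through 11 and 13, and mild hydrolysis of 12 and 13 gives the one ketone 14; the closest known reactions are the thermal aromatic Claisen rearrangement of 2-substituted allyl aryl ethers and the tandem Claisen rearrangement of 2-methylene-1,3-bis(aryloxy)propanes.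

**Compound list**
1 | 2-chloro-1,3-dimethoxybenzene | COc1cccc(OC)c1Cl | starting material
2 | 2-(4-chloro-3,5-dimethoxyphenyl)-4,4,5,5-tetramethyl-1,3,2-dioxaborolane (not isolated) | COc1cc(B2OC(C)(C)C(C)(C)O2)cc(OC)c1Cl | intermediate
3 | 4-chloro-3,5-dimethoxyphenol | COc1cc(O)cc(OC)c1Cl | intermediate
4 | methyl 3-hydroxy-5-methylbenzoate | COC(=O)c1cc(C)cc(O)c1 | starting material
5 | 1,3-dichloropropan-2-one | ClCC(=O)CCl | starting material
6 | methyl 3-(3-chloro-2-oxopropoxy)-5-methylbenzoate | COC(=O)c1cc(C)cc(OCC(=O)CCl)c1 | intermediate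
7 | methyl 3-[3-(4-chloro-3,5-dimethoxyphenoxy)-2-oxopropoxy]-5-methylbenzoate | COC(=O)c1cc(C)cc(OCC(=O)COc2cc(OC)c(Cl)c(OC)c2)c1 | intermediate
8 | methyl 3-{[(1Z)-3-(4-chloro-3,5-dimethoxyphenoxy)-2-(trimethylsilyloxy)prop-1-en-1-yl]oxy}-5-methylbenzoate (not isolated; geometry of no consequence) | COC(=O)c1cc(C)cc(O/C=C(\O[Si](C)(C)C)COc2cc(OC)c(Cl)c(OC)c2)c1 | intermediate
9 | methyl 3-{[(2Z)-3-(4-chloro-3,5-dimethoxyphenoxy)-2-(trimethylsilyloxy)prop-2-en-1-yl]oxy}-5-methylbenzoate (not isolated; geometry of no consequence) | COC(=O)c1cc(C)cc(OC/C(O[Si](C)(C)C)=C/Oc2cc(OC)c(Cl)c(OC)c2)c1 | intermediate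
10 | methyl 3-({1-[3-chloro-2,4-dimethoxy-6-(trimethylsilyloxy)phenyl]-2-(trimethylsilyloxy)prop-2-en-1-yl}oxy)-5-methylbenzoate (racemic, not isolated) | COC(=O)c1cc(C)cc(OC(C(=C)O[Si](C)(C)C)c2c(O[Si](C)(C)C)cc(OC)c(Cl)c2OC)c1 | intermediate
11 | methyl 2-[1-(4-chloro-3,5-dimethoxyphenoxy)-2-(trimethylsilyloxy)prop-2-en-1-yl]-5-methyl-3-(trimethylsilyloxy)benzoate (racemic, not isolated) | COC(=O)c1cc(C)cc(O[Si](C)(C)C)c1C(Oc1cc(OC)c(Cl)c(OC)c1)C(=C)O[Si](C)(C)C | intermediate
12 | methyl 2-{(2Z)-3-[3-chloro-2,4-dimethoxy-6-(trimethylsilyloxy)phenyl]-2-(trimethylsilyloxy)prop-2-en-1-yl}-5-methyl-3-(trimethylsilyloxy)benzoate (not isolated; geometry of no consequence) | COC(=O)c1cc(C)cc(O[Si](C)(C)C)c1C/C(O[Si](C)(C)C)=C/c1c(O[Si](C)(C)C)cc(OC)c(Cl)c1OC | intermediate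
13 | methyl 2-{(1Z)-3-[3-chloro-2,4-dimethoxy-6-(trimethylsilyloxy)phenyl]-2-(trimethylsilyloxy)prop-1-en-1-yl}-5-methyl-3-(trimethylsilyloxy)benzoate (not isolated; geometry of no consequence) | COC(=O)c1cc(C)cc(O[Si](C)(C)C)c1/C=C(\O[Si](C)(C)C)Cc1c(O[Si](C)(C)C)cc(OC)c(Cl)c1OC | intermediate
14 | methyl 2-[3-(3-chloro-6-hydroxy-2,4-dimethoxyphenyl)-2-oxopropyl]-3-hydroxy-5-methylbenzoate | COC(=O)c1cc(C)cc(O)c1CC(=O)Cc1c(O)cc(OC)c(Cl)c1OC | target

**Step count**
Total step count: 4. Longest linear sequence: 3 steps (1 → 3 → 7 → 14, or 4 → 6 → 7 → 14).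

**Three steps most likely to fail**

Step 4 (the proposed new relay rearrangement). The risks are loss of the enol silane before the second shift, ionisation of the doubly activated benzylic/allylic aryl ethers 10 and 11 leading to [1,3] products, and partial reaction of ring A at C4 instead of C2 (that isomer would be removed by chromatography). The fallback uses known chemistry, sets out from 4 and 3 and comes back at 14; it shares the ring A C2/C4 question. Phenol 4 is O-alkylated with 3-chloro-2-(chloromethyl)prop-1-ene (4 equiv, K2CO3, acetone) to methyl 3-{[2-(chloromethyl)prop-2-en-1-yl]oxy}-5-methylbenzoate F1. F1 alkylates phenol 3 (K2CO3, KI, DMF) to methyl 3-({2-[(4-chloro-3,5-dimethoxyphenoxy)methyl]prop-2-en-1-yl}oxy)-5-methylbenzoate F2. The known thermal tandem Claisen rearrangement of such 2-methylene-1,3-bis(aryloxy)propanes (N,N-diethylaniline, 190 °C) gives methyl 2-{2-[(3-chloro-6-hydroxy-2,4-dimethoxyphenyl)methyl]prop-2-en-1-yl}-3-hydroxy-5-methylbenzoate F3. Lemieux–Johnson cleavage of the exocyclic methylene of F3 (OsO4 cat., NaIO4, 2,6-lutidine, dioxane/H2O) gives 14.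

Step 3. The chloro ketone 6 is base-sensitive (enolisation, Favorskii-type and aldol pathways) and the electron-rich phenoxide of 3 can also react at carbon. The fallback makes the second ether bond at the alcohol oxidation level; it sets out from 6 and comes back at 7. Ketone 6 is reduced (NaBH4, MeOH, 0 °C) to methyl 3-(3-chloro-2-hydroxypropoxy)-5-methylbenzoate F4. With K2CO3 and phenol 3 in DMF at 80 °C, F4 closes to methyl 3-methyl-5-(oxiran-2-ylmethoxy)benzoate F5, which the phenoxide opens at the terminal carbon to methyl 3-[3-(4-chloro-3,5-dimethoxyphenoxy)-2-hydroxypropoxy]-5-methylbenzoate F6. Dess–Martin periodinane (CH2Cl2, rt) oxidises F6 to 7.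

Step 2. Double substitution and self-condensation of 1,3-dichloroacetone can erode the yield of the mono-ether. The fallback avoids the dichloro ketone; it sets out from 4 and comes back at 7. Phenol 4 is alkylated with 2,3-dichloroprop-1-ene (K2CO3, acetone, reflux) to methyl 3-[(2-chloroprop-2-en-1-yl)oxy]-5-methylbenzoate F7. The vinyl chloride of F7 is converted with NBS in aqueous MeCN into methyl 3-(3-bromo-2-oxopropoxy)-5-methylbenzoate F8. F8 alkylates phenol 3 (K2CO3, acetone, rt) to give 7.

**Further compounds**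
F1 | step 4 | methyl 3-{[2-(chloromethyl)prop-2-en-1-yl]oxy}-5-methylbenzoate | COC(=O)c1cc(C)cc(OCC(=C)CCl)c1
F2 | step 4 | methyl 3-({2-[(4-chloro-3,5-dimethoxyphenoxy)methyl]prop-2-en-1-yl}oxy)-5-methylbenzoate | COC(=O)c1cc(C)cc(OCC(=C)COc2cc(OC)c(Cl)c(OC)c2)c1
F3 | step 4 | methyl 2-{2-[(3-chloro-6-hydroxy-2,4-dimethoxyphenyl)methyl]prop-2-en-1-yl}-3-hydroxy-5-methylbenzoate | COC(=O)c1cc(C)cc(O)c1CC(=C)Cc1c(O)cc(OC)c(Cl)c1OC
F4 | step 3 | methyl 3-(3-chloro-2-hydroxypropoxy)-5-methylbenzoate (racemic) | COC(=O)c1cc(C)cc(OCC(O)CCl)c1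
F5 | step 3 | methyl 3-methyl-5-(oxiran-2-ylmethoxy)benzoate (racemic) | COC(=O)c1cc(C)cc(OCC2CO2)c1
F6 | step 3 | methyl 3-[3-(4-chloro-3,5-dimethoxyphenoxy)-2-hydroxypropoxy]-5-methylbenzoate (racemic) | COC(=O)c1cc(C)cc(OCC(O)COc2cc(OC)c(Cl)c(OC)c2)c1
F7 | step 2 | methyl 3-[(2-chloroprop-2-en-1-yl)oxy]-5-methylbenzoate | COC(=O)c1cc(C)cc(OCC(Cl)=C)c1
F8 | step 2 | methyl 3-(3-bromo-2-oxopropoxy)-5-methylbenzoate | COC(=O)c1cc(C)cc(OCC(=O)CBr)c1
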